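## Structural features

- The target is a lignin-type β-O-4 ketone. A three-carbon chain Cα(=O)–Cβ(H)(OAr)–CγH2OH carries a 4-hydroxy-3,5-dimethoxyphenyl (syringyl) ring on Cα, and the oxygen on Cβ is the phenolic oxygen of vanillic acid.
- Cβ is the only stereocentre. Reading the SMILES gives it as (R) (OAr > C=O > CH2OH > H), and there is no neighbouring stereocentre to relay from.
- Cβ–H is α to an aryl ketone and geminal to an aryloxy group, so base racemises it. The γ-hydroxyl also opens retro-aldol loss of formaldehyde and β-elimination of water to an α-aryloxy enone.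
- The free syringyl phenol is oxidation-sensitive, and the carboxylic acid and primary alcohol are competing nucleophiles.
- Both aromatic rings are commodity units, so the real difficulty is the Cβ–O(aryl) bond with defined configuration next to the ketone, and keeping that configuration to the end.
- The key step exploits this feature: if the carbonyl oxygen on Cα is replaced by a methylene group, CH2=Cα–Cβ becomes an allyl unit. The Cβ–OAr bond is then an allylic ether bond that a π-allylpalladium complex can form from either enantiomer of a racemic precursor, and the Cγ oxygen (the oxygen of an oxirane spanning Cβ–Cγ) serves as leaving group and internal base.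

## Logic of the disconnections

**10 ⇒ 9.** The two O–CH2Ph bonds (syringyl ether and carboxyl ester) are cut. Both groups fall in one neutral hydrogenolysis, so nothing acidic or basic touches Cβ after the ketone exists. The demand is that O-debenzylation outruns reduction of the aryl ketone and hydrogenolysis of the Cβ–O bond.

**9 ⇒ 7 (through 8).** The Cα=O bond is traced back to Cα=CH2. This costs one carbon, lost as formaldehyde. The gain is that Cβ in 7 is an ordinary allylic ether carbon, configurationally robust, and that 7 contains the allyl unit needed for the key step. The demand is an oxidative cleavage that selects the alkene over two alkoxy-substituted rings and has a neutral work-up.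

**7 ⇒ 4 + 6 (key).** The Cβ–O(aryl) bond is cut. In one sentence, the route is a palladium-catalysed dynamic kinetic asymmetric allylic etherification of racemic 4 by phenol 6. The cut divides the molecule into two fragments of similar size, neither of which needs a stereocentre, and the configuration comes from the catalyst, with no chiral pool and no resolution. The demands are attack at the substituted allyl terminus, interconversion of the diastereomeric π-allyl complexes faster than their capture, and ligand control of which one is captured.

**4 ⇒ 2 + 3.** The Cα–aryl bond and the oxirane Cβ–O bond are cut. An aryl halide and an allenol give the whole 2-aryl-substituted vinyl oxirane in one palladium-catalysed operation, with no organometallic reagent. The demand is that the aryl group goes to the central allene carbon and that three-membered closure beats five-membered closure.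

**2 ⇒ 1 and 6 ⇒ 5.** The O–benzyl bonds are cut. Benzyl is chosen for both positions because it survives carbonate, zerovalent palladium and ozone, and both groups leave together in the last step.

## Other disconnections considered

**Alternative 1: (the first route to come to mind).** Cut Cβ–O by SN2 at the ketone oxidation level and Cβ–Cγ by an aldol reaction.
- Forward: 1-[4-(benzyloxy)-3,5-dimethoxyphenyl]-2-bromoethan-1-one A1 alkylates 6 to give aryloxy ketone A2. Base-mediated hydroxymethylation with formaldehyde then gives the keto alcohol A3, the racemate of 9.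
- Ground for rejection: the stereocentre is created by an enolate under basic, reversible conditions in which the product itself enolises. No catalyst control can outlast that epimerisation, so the route ends in a racemate and loses at least half the material in a resolution. The chosen plan makes the same bond at the alkene oxidation level, where the centre is stable.

**Alternative 2:** Cut the Cα–aryl bond, with Cβ from the chiral pool.
- Forward: Mitsunobu inversion of methyl (2S)-3-[(tert-butyldimethylsilyl)oxy]-2-hydroxypropanoate A4 with 6 and amide exchange would give the N-methoxy-N-methylamide A5. The key step is acylation of the aryllithium A6 (from 2) by A5.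
- Ground for rejection: the α-aryloxy amide and the ketone product are exposed to a strongly basic organolithium, which invites enolisation and loss of enantiopurity. A6 would also attack the benzoate ester of A5, forcing a different ester and an acidic deprotection. Cγ–OH needs its own protecting group, and the count rises by three or more steps.

**Alternative 3:** Keep the skeleton and set Cβ by dynamic kinetic resolution.
- Forward: the racemic β-keto ester A7 is reduced with RuCl(p-cymene)[(S,S)-TsDPEN] and HCO2H/Et3N to the β-hydroxy ester A8. Reduction of the aliphatic ester and re-oxidation of the benzylic alcohol would then be needed to reach 9.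
- Ground for rejection: it is stereoconvergent like the chosen plan, but it is a redox detour. Two stereocentres are set to keep one, the ketone is destroyed and remade, the re-oxidation must spare the primary alcohol, and the hydride step must spare the benzoate. It is at least three steps longer.

Key step: step 4

Assumption: the sense of induction in step 4 is taken from the parent butadiene monoepoxide series, where the (R,R)-ligand is recalled (not verified) to give the (S)-configured X–CH(CH2OH)–vinyl product; if the central aryl group reverses it, the mirror-image ligand is used and nothing else changes.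

## Route

Step 1
Reactants: 1 4-bromo-2,6-dimethoxyphenol
Product: 2 2-(benzyloxy)-5-bromo-1,3-dimethoxybenzene
Conditions: BnBr (1.1 equiv), K2CO3 (1.5 equiv), DMF, rt
Reagents that add atoms: benzyl bromide, BrCc1ccccc1
Why: Williamson ether synthesis; the phenoxide of 1 is flanked by two methoxy groups but should benzylate cleanly with a primary benzylic bromide, and the aryl bromide is inert to carbonate.

Step 2
Reactants: 2 2-(benzyloxy)-5-bromo-1,3-dimethoxybenzene; 3 buta-2,3-dien-1-ol
Product: 4 racemic 2-{1-[4-(benzyloxy)-3,5-dimethoxyphenyl]ethenyl}oxirane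
Conditions: Pd(PPh3)4 (5 mol %), K2CO3 (2 equiv), DMF, 80 °C
Reagents that add atoms: none
Why: Palladium-catalysed coupling–cyclisation of a 2,3-allenol with an aryl halide: oxidative addition of 2 to zerovalent palladium, carbopalladation of the allene with the aryl group going to the central carbon, and attack of the alkoxide on the adjacent terminus of the η3-allyl complex (3-exo closure) should give the vinyl oxirane; no stereocontrol is needed because step 4 is stereoconvergent.

Step 3
Reactants: 5 vanillic acid (4-hydroxy-3-methoxybenzoic acid)
Product: 6 benzyl 4-hydroxy-3-methoxybenzoate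
Conditions: BnBr (1.05 equiv), KHCO3 (1.2 equiv), DMF, 40 °C
Reagents that add atoms: benzyl bromide, BrCc1ccccc1
Why: Carboxylate O-alkylation (SN2); hydrogencarbonate deprotonates the carboxylic acid but not the phenol, so the phenol stays free for step 4.

Step 4
Reactants: 4 racemic 2-{1-[4-(benzyloxy)-3,5-dimethoxyphenyl]ethenyl}oxirane; 6 benzyl 4-hydroxy-3-methoxybenzoate (1.1 equiv)
Product: 7 benzyl 4-{[(2S)-3-[4-(benzyloxy)-3,5-dimethoxyphenyl]-1-hydroxybut-3-en-2-yl]oxy}-3-methoxybenzoate
Conditions: Pd2(dba)3·CHCl3 (2.5 mol %), (R,R)-DACH-naphthyl ligand N,N'-[(1R,2R)-cyclohexane-1,2-diyl]bis[2-(diphenylphosphanyl)-1-naphthamide] (7.5 mol %), CH2Cl2, 0 °C to rt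
Reagents that add atoms: none
Why: Zerovalent palladium ionises both enantiomers of 4 with inversion to zwitterionic 2-aryl-η3-allylpalladium alkoxides, which are diastereomeric under the chiral ligand and interconvert by η3–η1–η3 slippage through the unsubstituted CH2 terminus faster than they are captured. The alkoxide deprotonates the phenol of 6, which is about as acidic as the imide pronucleophiles typical of this chemistry, and the hydrogen-bonded phenoxide attacks the neighbouring allyl terminus anti to palladium, forming the Cβ–O bond and releasing the catalyst. The closest known reactions are the palladium-catalysed dynamic kinetic asymmetric addition of acidic pronucleophiles to butadiene monoepoxide and the deracemising phenol etherification of Morita–Baylis–Hillman carbonates, whose π-allyl also carries a substituent on the central carbon and also gives a branched aryl ether beside a 1,1-disubstituted alkene. No ring is closed. The one new stereocentre is controlled by the ligand, which decides which of the equilibrating π-allyl diastereomers is attacked (Curtin–Hammett); the (R,R)-ligand is proposed by analogy with the parent vinyl oxirane and is expected to give the (S)-ether. Branched over linear attack is secured by the internal alkoxide, which generates the nucleophile next to the substituted terminus. Phenol over the primary alcohol of 7 as nucleophile is secured by the large acidity difference. Reionisation of 7 is held back by working at or below room temperature and stopping when 4 is consumed.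

Step 5
Reactants: 7 benzyl 4-{[(2S)-3-[4-(benzyloxy)-3,5-dimethoxyphenyl]-1-hydroxybut-3-en-2-yl]oxy}-3-methoxybenzoate
Product: 9 benzyl 4-{[(2R)-1-[4-(benzyloxy)-3,5-dimethoxyphenyl]-3-hydroxy-1-oxopropan-2-yl]oxy}-3-methoxybenzoate, via secondary ozonide 8 (not isolated)
Conditions: O3, CH2Cl2, −78 °C, Sudan Red 7B as end-point indicator; then PPh3 (1.2 equiv), −78 °C to rt
Reagents that add atoms: ozone, [O-][O+]=O
Why: Ozonolysis by the Criegee mechanism with reductive work-up: the electron-rich 1,1-disubstituted styrene-type alkene should add ozone far faster than the alkoxyarenes or the benzylic C–H bonds, and PPh3 reduces ozonide 8 under neutral conditions so the now enolisable Cβ never meets base; the configuration is untouched and the descriptor changes from S to R only because the new carbonyl carbon outranks CH2OH.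

Step 6
Reactants: 9 benzyl 4-{[(2R)-1-[4-(benzyloxy)-3,5-dimethoxyphenyl]-3-hydroxy-1-oxopropan-2-yl]oxy}-3-methoxybenzoate
Product: 10 4-{[(2R)-3-hydroxy-1-(4-hydroxy-3,5-dimethoxyphenyl)-1-oxopropan-2-yl]oxy}-3-methoxybenzoic acid (CNP0507417.1)
Conditions: H2 (1 atm), 10% Pd/C, EtOAc, rt, stopped at uptake of two equivalents
Reagents that add atoms: none
Why: Catalytic hydrogenolysis of the benzyl ether and the benzyl ester in one neutral operation; O-benzyl cleavage should be much faster than reduction of an electron-rich aryl ketone in ethyl acetate, debenzylation beside such a ketone being standard practice with lignin-type aryloxy ketones, and no acid or base touches the stereocentre.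

## Compound list

1 | 4-bromo-2,6-dimethoxyphenol | COc1cc(Br)cc(OC)c1O | starting material
2 | 2-(benzyloxy)-5-bromo-1,3-dimethoxybenzene | COc1cc(Br)cc(OC)c1OCc1ccccc1 | intermediate
3 | buta-2,3-dien-1-ol | C=C=CCO | starting material
4 | racemic 2-{1-[4-(benzyloxy)-3,5-dimethoxyphenyl]ethenyl}oxirane | C=C(C1CO1)c1cc(OC)c(OCc2ccccc2)c(OC)c1 | intermediate
5 | vanillic acid (4-hydroxy-3-methoxybenzoic acid) | COc1cc(C(=O)O)ccc1O | starting material
6 | benzyl 4-hydroxy-3-methoxybenzoate | COc1cc(C(=O)OCc2ccccc2)ccc1O | intermediate
7 | benzyl 4-{[(2S)-3-[4-(benzyloxy)-3,5-dimethoxyphenyl]-1-hydroxybut-3-en-2-yl]oxy}-3-methoxybenzoate | COc1cc(C(=O)OCc2ccccc2)ccc1O[C@H](CO)C(=C)c1cc(OC)c(OCc2ccccc2)c(OC)c1 | intermediate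
8 | benzyl 4-{[(1R)-1-{3-[4-(benzyloxy)-3,5-dimethoxyphenyl]-1,2,4-trioxolan-3-yl}-2-hydroxyethyl]oxy}-3-methoxybenzoate (secondary ozonide, both epimers at the trioxolane carbon) | COc1cc(C(=O)OCc2ccccc2)ccc1O[C@H](CO)C1(OOCO1)c1cc(OC)c(OCc2ccccc2)c(OC)c1 | intermediate (not isolated)
9 | benzyl 4-{[(2R)-1-[4-(benzyloxy)-3,5-dimethoxyphenyl]-3-hydroxy-1-oxopropan-2-yl]oxy}-3-methoxybenzoate | COc1cc(C(=O)OCc2ccccc2)ccc1O[C@H](CO)C(=O)c1cc(OC)c(OCc2ccccc2)c(OC)c1 | intermediate
10 | 4-{[(2R)-3-hydroxy-1-(4-hydroxy-3,5-dimethoxyphenyl)-1-oxopropan-2-yl]oxy}-3-methoxybenzoic acid | COc1cc(C(=O)O)ccc1O[C@H](CO)C(=O)c1cc(OC)c(O)c(OC)c1 | target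

## Step count and least certain steps

Total step count: 6. Longest linear sequence: 5 steps (steps 1, 2, 4, 5, 6).

**Step 4 (key step).**
- What may go wrong: attack at the unsubstituted allyl terminus, because the aryl group on the central carbon crowds the substituted one; partial population of the anti-configured π-allyl isomer, which leads to the opposite enantiomer through the same face of attack and so lowers or reverses the selectivity; and reionisation of the product, since the ester-bearing aryloxide is a fair leaving group, with racemisation and drift to the linear ether.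
- Fallback, from 4 back to 7 (resolution followed by stereospecific displacement in place of catalyst-controlled dynamic C–O formation): hydrolytic kinetic resolution of 4 with (salen)Co(OAc) and 0.45 equiv of water gives (2R)-3-[4-(benzyloxy)-3,5-dimethoxyphenyl]but-3-ene-1,2-diol F1. The catalyst is a trivalent cobalt complex, salen being the N,N'-bis(3,5-di-tert-butylsalicylidene)cyclohexane-1,2-diamine dianion, used as the enantiomer that hydrolyses (R)-4. Silylation of the primary hydroxyl (TBSCl, imidazole, CH2Cl2, 0 °C) gives (2R)-3-[4-(benzyloxy)-3,5-dimethoxyphenyl]-1-[(tert-butyldimethylsilyl)oxy]but-3-en-2-ol F2. Mitsunobu etherification with 6 (PPh3, DIAD, toluene, 0 °C) inverts the carbinol carbon and gives benzyl 4-{[(2S)-3-[4-(benzyloxy)-3,5-dimethoxyphenyl]-1-[(tert-butyldimethylsilyl)oxy]but-3-en-2-yl]oxy}-3-methoxybenzoate F3. Desilylation with TBAF buffered by AcOH in THF returns to 7.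

**Step 2.**
- What may go wrong: the zerovalent palladium that forms the vinyl oxirane can reopen it, leading to isomerisation or oligomerisation; five-membered closure to a dihydrofuran can compete; and oxidative addition of the electron-rich bromide may be slow.
- Fallback, from 2 back to 4 (a stepwise carbonyl route in place of the allene carbopalladation): bromine–lithium exchange (n-BuLi, THF, −78 °C) gives [4-(benzyloxy)-3,5-dimethoxyphenyl]lithium F4, which adds to acrolein to give 1-[4-(benzyloxy)-3,5-dimethoxyphenyl]prop-2-en-1-ol F5. Oxidation with MnO2 gives 1-[4-(benzyloxy)-3,5-dimethoxyphenyl]prop-2-en-1-one F6. Weitz–Scheffer epoxidation (H2O2, NaOH, MeOH, 0 °C) gives [4-(benzyloxy)-3,5-dimethoxyphenyl](oxiran-2-yl)methanone F7. Wittig methylenation (Ph3P=CH2 from methyltriphenylphosphonium bromide and KOtBu, THF, 0 °C) returns to 4.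

**Step 5.**
- What may go wrong: over-oxidation of the alkoxy-substituted rings or of the benzyl groups once the alkene is consumed; abnormal fragmentation of the carbonyl oxide next to the oxygen-bearing carbon; and epimerisation during purification of the ketone.
- Fallback, from 7 back to 9 (two steps through an isolable triol, without ozone): dihydroxylation (OsO4 cat., N-methylmorpholine N-oxide, acetone–water) gives benzyl 4-{[(2R)-3-[4-(benzyloxy)-3,5-dimethoxyphenyl]-1,3,4-trihydroxybutan-2-yl]oxy}-3-methoxybenzoate F8 as a mixture of epimers at the tertiary carbinol. Glycol cleavage of its only vicinal diol with NaIO4 in THF–water gives 9.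

**Step 6.**
- What may go wrong: reduction of the aryl ketone to the benzylic alcohol, or hydrogenolytic cleavage of the activated Cβ–O bond, before both benzyl groups are gone.
- Fallback, from 9 directly to 10 (non-reductive Lewis-acid debenzylation): BCl3 with pentamethylbenzene as cation scavenger in CH2Cl2 at −78 °C, which cleaves the aryl benzyl ether and the benzyl ester without hydrogen; no new intermediate is formed.

## Further compounds

F1 | step 4 | (2R)-3-[4-(benzyloxy)-3,5-dimethoxyphenyl]but-3-ene-1,2-diol | O[C@@H](CO)C(=C)c1cc(OC)c(OCc2ccccc2)c(OC)c1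
F2 | step 4 | (2R)-3-[4-(benzyloxy)-3,5-dimethoxyphenyl]-1-[(tert-butyldimethylsilyl)oxy]but-3-en-2-ol | O[C@@H](CO[Si](C)(C)C(C)(C)C)C(=C)c1cc(OC)c(OCc2ccccc2)c(OC)c1
F3 | step 4 | benzyl 4-{[(2S)-3-[4-(benzyloxy)-3,5-dimethoxyphenyl]-1-[(tert-butyldimethylsilyl)oxy]but-3-en-2-yl]oxy}-3-methoxybenzoate | COc1cc(C(=O)OCc2ccccc2)ccc1O[C@H](CO[Si](C)(C)C(C)(C)C)C(=C)c1cc(OC)c(OCc2ccccc2)c(OC)c1
F4 | step 2 | [4-(benzyloxy)-3,5-dimethoxyphenyl]lithium | [Li]c1cc(OC)c(OCc2ccccc2)c(OC)c1
F5 | step 2 | 1-[4-(benzyloxy)-3,5-dimethoxyphenyl]prop-2-en-1-ol (racemic) | C=CC(O)c1cc(OC)c(OCc2ccccc2)c(OC)c1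
F6 | step 2 | 1-[4-(benzyloxy)-3,5-dimethoxyphenyl]prop-2-en-1-one | C=CC(=O)c1cc(OC)c(OCc2ccccc2)c(OC)c1
F7 | step 2 | [4-(benzyloxy)-3,5-dimethoxyphenyl](oxiran-2-yl)methanone (racemic) | O=C(C1CO1)c1cc(OC)c(OCc2ccccc2)c(OC)c1
F8 | step 5 | benzyl 4-{[(2R)-3-[4-(benzyloxy)-3,5-dimethoxyphenyl]-1,3,4-trihydroxybutan-2-yl]oxy}-3-methoxybenzoate (both epimers at C3) | COc1cc(C(=O)OCc2ccccc2)ccc1O[C@H](CO)C(O)(CO)c1cc(OC)c(OCc2ccccc2)c(OC)c1
F0 | step 6 | none | none
A1 | alternative 1 | 1-[4-(benzyloxy)-3,5-dimethoxyphenyl]-2-bromoethan-1-one | COc1cc(C(=O)CBr)cc(OC)c1OCc1ccccc1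
A2 | alternative 1 | benzyl 4-{2-[4-(benzyloxy)-3,5-dimethoxyphenyl]-2-oxoethoxy}-3-methoxybenzoate | COc1cc(C(=O)OCc2ccccc2)ccc1OCC(=O)c1cc(OC)c(OCc2ccccc2)c(OC)c1
A3 | alternative 1 | racemic benzyl 4-{[1-[4-(benzyloxy)-3,5-dimethoxyphenyl]-3-hydroxy-1-oxopropan-2-yl]oxy}-3-methoxybenzoate | COc1cc(C(=O)OCc2ccccc2)ccc1OC(CO)C(=O)c1cc(OC)c(OCc2ccccc2)c(OC)c1
A4 | alternative 2 | methyl (2S)-3-[(tert-butyldimethylsilyl)oxy]-2-hydroxypropanoate | O[C@@H](CO[Si](C)(C)C(C)(C)C)C(=O)OC
A5 | alternative 2 | benzyl 4-{[(2R)-3-[(tert-butyldimethylsilyl)oxy]-1-[methoxy(methyl)amino]-1-oxopropan-2-yl]oxy}-3-methoxybenzoate | COc1cc(C(=O)OCc2ccccc2)ccc1O[C@H](CO[Si](C)(C)C(C)(C)C)C(=O)N(C)OC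
A6 | alternative 2 | [4-(benzyloxy)-3,5-dimethoxyphenyl]lithium | [Li]c1cc(OC)c(OCc2ccccc2)c(OC)c1
A7 | alternative 3 | ethyl 2-{4-[(benzyloxy)carbonyl]-2-methoxyphenoxy}-3-[4-(benzyloxy)-3,5-dimethoxyphenyl]-3-oxopropanoate (racemic) | COc1cc(C(=O)OCc2ccccc2)ccc1OC(C(=O)OCC)C(=O)c1cc(OC)c(OCc2ccccc2)c(OC)c1
A8 | alternative 3 | ethyl (2S)-2-{4-[(benzyloxy)carbonyl]-2-methoxyphenoxy}-3-[4-(benzyloxy)-3,5-dimethoxyphenyl]-3-hydroxypropanoate (carbinol configuration set by the catalyst, lost later) | COc1cc(C(=O)OCc2ccccc2)ccc1O[C@H](C(=O)OCC)C(O)c1cc(OC)c(OCc2ccccc2)c(OC)c1
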